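The cyclohexane ring (C5–C10; C10 = quaternary carbon, C6 = carbinol, C7/C8 = lactone fusion) is closed in one thermal operation from an acyclic allyl (Z)-dienyl ether carrying a 2-(methoxycarbonyl)allylboronate. A Claisen rearrangement forms C5–C10 and, with it, the quaternary centre, its vinyl group (the later oxirane) and a C6 aldehyde; this aldehyde is trapped at once by intramolecular allylboration, which forms C6–C7, the C6 hydroxyl and the C11 exo-methylene. The step exploits the γ,δ-unsaturated carbonyl relation C6–C5–C10–C1=C2 and the homoallylic relation between O6 and the lactone methylene. C8 and C9 come from D-erythronolactone; C1 is set last by iodocyclisation from the C15 aldehyde.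

Key step: step 14

Remark (numbering): C1/C2 = oxirane (earlier vinyl) carbons on C10; C3 = CH2 and C4 = central carbon of the acrolein unit, C15 = its CHO; C5–C10 = ring carbons (C5 bears C4, C6 the free OH, C7 the lactone α-carbon C11, C8 the lactone oxygen, C9 the isobutyrate, C10 the methyl C14); C12 = lactone carbonyl, C13 = lactone exo-methylene.

Remark (assumption): 22 is written as the open hydroxy enal; it may equilibrate with its five-membered lactol (O6–C15), which should not change steps 18 and 19.

Step 1
Reactants: 1 methyl 2,2-dimethoxyacetate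
Product: 2 N-methoxy-N-methyl-2,2-dimethoxyacetamide (Weinreb amide)
Conditions: MeNHOMe·HCl, i-PrMgCl, THF, −20 °C to 0 °C
Reagents that add atoms: N,O-dimethylhydroxylamine hydrochloride, CNOC.Cl
Why: Weinreb amidation of a methyl ester by the chloromagnesium amide made in the flask; no stereocentre is involved.

Step 2
Reactants: 2 Weinreb amide
Product: 3 1,1-dimethoxybut-3-yn-2-one
Conditions: HC≡CMgBr, THF, 0 °C; cold aq. NaHSO4
Reagents that add atoms: ethynylmagnesium bromide, C#C[Mg]Br
Why: Acylation of an alkynyl Grignard reagent by a Weinreb amide should stop at the ynone because the chelated tetrahedral adduct survives until the acidic quench.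

Step 3
Reactants: 3 ynone
Product: 4 (Z)-4-iodo-1,1-dimethoxybut-3-en-2-one
Conditions: NaI, AcOH, 20 °C, dark
Reagents that add atoms: sodium iodide, [Na+].[I-]
Why: Anti hydroiodination of a terminal ynone (conjugate addition of iodide, then protonation) should give the (Z)-β-iodo enone under kinetic control.

Step 4
Reactants: 4 (Z)-iodo enone
Product: 5 (Z)-1-iodo-3-(dimethoxymethyl)buta-1,3-diene
Conditions: Ph3PCH3Br, NaN(SiMe3)2, THF, −78 °C to 0 °C
Reagents that add atoms: methyltriphenylphosphonium bromide, C[P+](c1ccccc1)(c1ccccc1)c1ccccc1.[Br-]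
Why: Wittig methylenation of the activated ketone at low temperature should outrun any attack on the vinyl iodide, so the (Z) geometry is kept.

Step 5
Reactants: 6 2,3-O-isopropylidene-D-erythronolactone
Product: 7 1-deoxy-3,4-O-isopropylidene-D-erythro-pent-2-ulofuranose (methyl hemiketal at C10, anomer mixture)
Conditions: MeLi, THF, −78 °C; H2O
Reagents that add atoms: methyllithium, [Li]C
Why: Single addition of MeLi to a γ-lactone at −78 °C stops at the lactol; C8 and C9 are taken unchanged from the chiral pool and the new hemiketal centre is lost in step 6.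

Step 6
Reactants: 7 lactol
Product: 8 open-chain methyl ketone (CH3–C10(=O), D-erythro cis-acetonide at C9/C8, C7H2–OTBS)
Conditions: TBSCl, imidazole, DMF, 0 °C to 20 °C
Reagents that add atoms: tert-butyldimethylsilyl chloride, CC(C)(C)[Si](C)(C)Cl
Why: Silylation of the primary hydroxyl of the open-chain tautomer (Curtin–Hammett; the tertiary hemiketal OH is too hindered) should trap the hydroxy ketone as its silyl ether.

Step 7
Reactants: 8 methyl ketone
Product: 9 ethyl (E)-enoate (C2 ester, C1=C10 trisubstituted, C9 trans to the ester)
Conditions: Ph3P=CHCO2Et, toluene, 90 °C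
Reagents that add atoms: ethyl (triphenylphosphoranylidene)acetate, CCOC(=O)C=P(c1ccccc1)(c1ccccc1)c1ccccc1
Why: Wittig olefination by a stabilised ylide is (E)-selective (larger group trans to the ester) and base-free, so the epimerisable C9 centre should stay intact.

Step 8
Reactants: 9 (E)-enoate
Product: 10 (E)-allylic alcohol (C2H2OH)
Conditions: i-Bu2AlH, CH2Cl2, −78 °C; aq. potassium sodium tartrate
Reagents that add atoms: none
Why: 1,2-Reduction of an enoate by i-Bu2AlH gives the allylic alcohol without touching the acetonide or silyl ether.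

Step 9
Reactants: 10 (E)-allylic alcohol; 5 (Z)-dienyl iodide
Product: 11 allyl (Z)-dienyl ether (C7 silyl ether)
Conditions: CuI (10 mol %), 3,4,7,8-tetramethyl-1,10-phenanthroline (20 mol %), Cs2CO3, toluene, 75 °C
Reagents that add atoms: none
Why: Ullmann-type copper-catalysed C–O coupling of a vinyl iodide with a primary allylic alcohol proceeds with retention of the (Z) geometry, and 75 °C should stay below the Claisen threshold of the product.

Step 10
Reactants: 11 allyl (Z)-dienyl ether
Product: 12 primary alcohol (C7H2OH)
Conditions: Bu4NF, THF, 0 °C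
Reagents that add atoms: none
Why: Fluoride cleavage of the silyl ether under basic conditions leaves the acid-labile enol ether and acetals untouched.

Step 11
Reactants: 12 primary alcohol
Product: 13 aldehyde (C7 aldehyde)
Conditions: Dess–Martin periodinane, pyridine, CH2Cl2, 0 °C
Reagents that add atoms: none
Why: Buffered Dess–Martin oxidation gives the α-alkoxy aldehyde, which is used at once so that C8 cannot epimerise.

Step 12
Reactants: 13 aldehyde
Product: 15 acetate of the hydroxy acrylate adduct (C7–OAc, C11(=C13H2)–CO2Me), via aluminium alkoxide 14 (not isolated)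
Conditions: methyl propiolate, i-Bu2AlH, N-methylmorpholine N-oxide, THF, 0 °C; then 13; then Ac2O, pyridine, DMAP, −20 °C to 20 °C
Reagents that add atoms: methyl propiolate, C#CC(=O)OC; acetic anhydride, CC(=O)OC(C)=O
Why: Vinylalumination (the α-aluminio acrylate from hydroalumination of the propiolate adds to the aldehyde) gives the Morita–Baylis–Hillman-type adduct without amine base, and the aluminium alkoxide is acetylated in the flask; the new C7 centre is irrelevant because it becomes sp2 in step 13.

Step 13
Reactants: 15 acetate
Product: 16 allylboronate (C7=C11 trisubstituted, C8 cis to CH2Bpin and trans to CO2Me)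
Conditions: B2pin2, CuCl (10 mol %), LiCl, KOAc, DMF, 20 °C
Reagents that add atoms: bis(pinacolato)diboron, CC1(C)OB(OC1(C)C)B1OC(C)(C)C(C)(C)O1
Why: Copper-catalysed SN2' borylation of a Morita–Baylis–Hillman acetate (boryl copper adds to the acrylate CH2, acetate leaves) should give the tiglate-type geometry with C8 trans to the ester.

Step 14
Reactants: 16 allylboronate
Product: 19 cyclohexanol (ring C5–C10 closed; free C6–OH; C7–C11(=CH2)CO2Me; C10 methyl plus vinyl; acetonide and dimethyl acetal kept), via Claisen aldehyde 17 (not isolated), via pinacol borate 18 (not isolated)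
Conditions: toluene (0.01 M), BHT, 125 °C, sealed tube; then MeOH–H2O, 20 °C
Reagents that add atoms: none
Why: Heating 16 should trigger a [3,3]-sigmatropic Claisen rearrangement of the allyl (Z)-dienyl ether through a chair transition state (C4 and the C10 methyl axial), which forms C5–C10 with its quaternary centre and unmasks the C6 aldehyde 17; this aldehyde is trapped at once by the tethered 2-(methoxycarbonyl)allylboronate in a closed six-membered Zimmerman–Traxler allylboration (C7 attacks C6, boron passes to O6, the double bond moves to C11=C13), so that the slower Cope rearrangement of the 1,5-diene in 17 and enolisation at C5 should not compete. The closest known reactions are the thermal Claisen rearrangement of allyl dienyl ethers and the thermal addition of 2-alkoxycarbonyl allylboronates to aldehydes, here run as a domino sequence. The one ring closed is the cyclohexane C5–C10, formed by 6-exo-trig attack of the allyl γ-carbon C7 on the C6 carbonyl in a chair that is fused to the boron chelate. C5 and C10 follow from the (Z)-enol ether and (E)-allyl geometries in the chair, and their sense relative to C9 from bond formation anti to the C9–O bond while C9–H turns toward the C10 methyl (1,2-allylic strain) and C8 sits inside; C6 and C7 follow from the allylboronate geometry (C8 cis to CH2B gives OH cis to the C7 side chain) and from the tether chair that keeps the C5, C7 and C8 substituents equatorial. The step needs π-facial selectivity in the sigmatropic event and a chair boron chelate; the acetonide-bearing C9 stereocentre and the stereodefined trisubstituted allylboronate are what should secure them.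

Step 15
Reactants: 19 cyclohexanol
Product: 20 lactone acetal (12,8-lactone; O6–C15 cyclic methyl acetal; free C9–OH)
Conditions: camphorsulfonic acid (0.2 equiv), MeOH, 20 °C; then toluene, 4 Å molecular sieves, 60 °C
Reagents that add atoms: none
Why: Acid-catalysed acetal exchange should first tie O6 to C15 as the five-membered cyclic methyl acetal (as in a Fischer glycosidation), so that after methanolysis of the acetonide only O8 can lactonise onto C12 (O9 cannot reach it); the anomeric centre C15 may be a mixture and is removed in step 17.

Step 16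
Reactants: 20 lactone acetal
Product: 21 C9 isobutyrate
Conditions: (i-PrCO)2O, DMAP, Et3N, CH2Cl2, 35 °C
Reagents that add atoms: isobutyric anhydride, CC(C)C(=O)OC(=O)C(C)C
Why: DMAP-catalysed acylation of the only free hydroxyl (axial C9–OH) installs the ester with no regiochemical choice.

Step 17
Reactants: 21 C9 isobutyrate
Product: 22 hydroxy enal (free C6–OH, C4(=CH2)–CHO, C10 vinyl)
Conditions: AcOH–H2O–THF (3:1:1), 40 °C
Reagents that add atoms: water, O
Why: Mild aqueous acid hydrolysis of the allylic cyclic methyl acetal releases the C15 aldehyde and the C6 hydroxyl together, leaving the lactone and the ester untouched.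

Step 18
Reactants: 22 hydroxy enal
Product: 23 iodo lactol (six-membered lactol O1–C15, CH2I at C1, (1R))
Conditions: NIS, MeCN–H2O (10:1), 0 °C to 20 °C, dark
Reagents that add atoms: N-iodosuccinimide, O=C1CCC(=O)N1I; water, O
Why: Iodocyclisation with participation of the aldehyde oxygen (halo-acetalisation, 6-exo) should deliver oxygen to C1 from the C5 side, anti to an iodonium ion formed on the open C9-side face of the only electron-rich alkene, through a trans-fused chair with CH2I equatorial, which corresponds to (1R); the lactol centre C15 is lost in step 19.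

Step 19
Reactants: 23 iodo lactol
Product: 24 target elemanolide
Conditions: K2CO3, MeCN, 20 °C
Reagents that add atoms: none
Why: Base opens the lactol to the C15 aldehyde and the C1 alkoxide, which closes the oxirane by Williamson displacement of the primary iodide with retention at C1.

Compound list
1 | methyl 2,2-dimethoxyacetate | COC(OC)C(=O)OC | starting material
2 | N-methoxy-N-methyl-2,2-dimethoxyacetamide | COC(OC)C(=O)N(C)OC | intermediate
3 | 1,1-dimethoxybut-3-yn-2-one | COC(OC)C(=O)C#C | intermediate
4 | (Z)-4-iodo-1,1-dimethoxybut-3-en-2-one | COC(OC)C(=O)/C=C\I | intermediate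
5 | (Z)-1-iodo-3-(dimethoxymethyl)buta-1,3-diene | COC(OC)C(=C)/C=C\I | intermediate
6 | 2,3-O-isopropylidene-D-erythronolactone, (3aR,6aR)-2,2-dimethyldihydrofuro[3,4-d][1,3]dioxol-4(3aH)-one | O=C1[C@@H]2OC(C)(C)O[C@@H]2CO1 | starting material
7 | 1-deoxy-3,4-O-isopropylidene-D-erythro-pent-2-ulofuranose (anomer mixture) | CC1(O)[C@@H]2OC(C)(C)O[C@@H]2CO1 | intermediate
8 | 5-O-(tert-butyldimethylsilyl)-1-deoxy-3,4-O-isopropylidene-D-erythro-pent-2-ulose (open-chain methyl ketone) | CC(=O)[C@@H]1OC(C)(C)O[C@@H]1CO[Si](C)(C)C(C)(C)C | intermediate
9 | ethyl (E)-2,3-dideoxy-3-C-methyl-4,5-O-isopropylidene-6-O-TBS-D-erythro-hex-2-enonate | CCOC(=O)/C=C(\C)[C@@H]1OC(C)(C)O[C@@H]1CO[Si](C)(C)C(C)(C)C | intermediate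
10 | (E)-allylic alcohol from 9 (C2H2OH, C1=C10, D-erythro acetonide, C7H2OTBS) | OC/C=C(\C)[C@@H]1OC(C)(C)O[C@@H]1CO[Si](C)(C)C(C)(C)C | intermediate
11 | allyl (Z)-dienyl ether, C7 silyl ether | COC(OC)C(=C)/C=C\OC/C=C(\C)[C@@H]1OC(C)(C)O[C@@H]1CO[Si](C)(C)C(C)(C)C | intermediate
12 | allyl (Z)-dienyl ether, C7 primary alcohol | COC(OC)C(=C)/C=C\OC/C=C(\C)[C@@H]1OC(C)(C)O[C@@H]1CO | intermediate
13 | allyl (Z)-dienyl ether, C7 aldehyde | COC(OC)C(=C)/C=C\OC/C=C(\C)[C@@H]1OC(C)(C)O[C@@H]1C=O | intermediate
14 | diisobutylaluminium alkoxide of the hydroxy acrylate adduct (C7 epimers) | COC(OC)C(=C)/C=C\OC/C=C(\C)[C@@H]1OC(C)(C)O[C@@H]1C(O[Al](CC(C)C)CC(C)C)C(=C)C(=O)OC | intermediate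
15 | acetate of the hydroxy acrylate adduct (C7 epimers) | COC(OC)C(=C)/C=C\OC/C=C(\C)[C@@H]1OC(C)(C)O[C@@H]1C(OC(C)=O)C(=C)C(=O)OC | intermediate
16 | 2-(methoxycarbonyl)allyl pinacol boronate carrying the allyl (Z)-dienyl ether (C8 cis to CH2B) | COC(OC)C(=C)/C=C\OC/C=C(\C)[C@@H]1OC(C)(C)O[C@@H]1/C=C(\CB2OC(C)(C)C(C)(C)O2)C(=O)OC | intermediate
17 | Claisen aldehyde (C6 aldehyde, C5 and C10 as in 24, allylboronate intact) | O=C[C@@H](C(=C)C(OC)OC)[C@](C)(C=C)[C@@H]1OC(C)(C)O[C@@H]1/C=C(\CB2OC(C)(C)C(C)(C)O2)C(=O)OC | intermediate
18 | pinacol borate of cyclohexanol 19 (O6–Bpin) | C=C(C(=O)OC)[C@H]1[C@@H](OB3OC(C)(C)C(C)(C)O3)[C@@H](C(=C)C(OC)OC)[C@](C)(C=C)[C@@H]2OC(C)(C)O[C@H]12 | intermediate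
19 | cyclohexanol: C5–C10 configured as in 24, C6–OH, C7–C(=CH2)CO2Me, C8/C9 acetonide, C10 methyl and vinyl, C5–C(=CH2)CH(OMe)2 | C=C(C(=O)OC)[C@H]1[C@@H](O)[C@@H](C(=C)C(OC)OC)[C@](C)(C=C)[C@@H]2OC(C)(C)O[C@H]12 | intermediate
20 | 12,8-lactone with O6–C15 cyclic methyl acetal and free C9–OH (C15 anomers) | C=C1C(=O)O[C@@H]2[C@@H]1[C@H]3OC(OC)C(=C)[C@H]3[C@](C)(C=C)[C@@H]2O | intermediate
21 | C9 isobutyrate of 20 | C=C1C(=O)O[C@@H]2[C@@H]1[C@H]3OC(OC)C(=C)[C@H]3[C@](C)(C=C)[C@@H]2OC(=O)C(C)C | intermediate
22 | hydroxy enal: 24 with a C10 vinyl group in place of the oxirane | C=C1C(=O)O[C@@H]2[C@@H]1[C@@H](O)[C@@H](C(=C)C=O)[C@](C)(C=C)[C@@H]2OC(=O)C(C)C | intermediate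
23 | iodo lactol: six-membered lactol C15(OH)–O–C1(R)(CH2I) trans-fused at C5/C10 (C15 anomers) | C=C1C(=O)O[C@@H]2[C@@H]1[C@@H](O)[C@H]3C(=C)C(O)O[C@@H](CI)[C@]3(C)[C@@H]2OC(=O)C(C)C | intermediate
24 | (1R,5R,6S,7S,8R,9S,10R)-1,2-epoxy-6-hydroxy-9-isobutyryloxy-15-oxoelema-3,11(13)-dien-12,8-olide (CNP0519565.1) | C=C1C(=O)O[C@@H]2[C@@H]1[C@@H](O)[C@@H](C(=C)C=O)[C@](C)([C@@H]1CO1)[C@@H]2OC(=O)C(C)C | target

Total step count: 19. Longest linear sequence: 15 steps (6 to 24, steps 5–19; the branch 1 to 5 joins in step 9).

Steps most likely to fail

Step 14. The sigmatropic event may lose π-facial control, so that C5/C10 form with the wrong sense relative to C9. At 125 °C the allylboronate may also erode (borotropic shift, protodeboronation), or the C6 borate may close onto the C12 ester before work-up. The fallback sets out from acetate 15 and returns at 19. Heating 15 in toluene at 125 °C should give, by the same Claisen rearrangement, the aldehyde acetate F1. F1 is then treated at 20 °C with Pd(PPh3)4 (5 mol %) and InI in THF–H2O. The π-allylpalladium complex of the Morita–Baylis–Hillman acetate is reduced to an allylindium species, which adds through its γ-carbon C7 to the C6 aldehyde (Barbier-type umpolung allylation) and closes the ring to 19. No boronate is exposed to heat, the ring closure runs at room temperature where lactonisation onto C12 is slow, and diastereomers from the Claisen stage can be separated at F1.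

Step 18. External water may open the iodonium ion instead of the tethered aldehyde oxygen, which would lose the facial control at C1, or iodonium formation at the neopentyl-type vinyl group may be too slow. The fallback sets out from 22 and returns at 24 in one operation. It is a catalytic asymmetric epoxidation of the unactivated terminal alkene with a titanium salalen catalyst (Ti(OiPr)4 plus a chiral salalen ligand, the antipode that gives (R)-epoxides from 1-alkenes) and aqueous H2O2 in CH2Cl2. The electron-poor enal and methylene lactone should not react under these electrophilic conditions. No new compound is made (F0).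

Step 9. The (Z)-iodide or the (Z)-enol ether may isomerise, carbonate may eliminate HI from 5, or the product may begin its Claisen rearrangement at the coupling temperature before the allylboronate is in place. The fallback sets out from 5 and 10 and returns at 11. Iodine–lithium exchange on 5 (t-BuLi, Et2O, −78 °C) and a quench with 2-isopropoxy-4,4,5,5-tetramethyl-1,3,2-dioxaborolane should give the (Z)-dienyl pinacol boronate F2 with retention. Oxidative Chan–Lam-type coupling of F2 with alcohol 10 (Cu(OAc)2, Et3N, air, 20 °C) should then give 11 at room temperature, again with retention of the alkene geometry.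

Further compounds
F1 | step 14 | aldehyde acetate from Claisen rearrangement of 15 (C6 aldehyde, C5 and C10 as in 24, C7 acetate epimers) | O=C[C@@H](C(=C)C(OC)OC)[C@](C)(C=C)[C@@H]1OC(C)(C)O[C@@H]1C(OC(C)=O)C(=C)C(=O)OC
F2 | step 9 | (Z)-2-[3-(dimethoxymethyl)buta-1,3-dien-1-yl]-4,4,5,5-tetramethyl-1,3,2-dioxaborolane | COC(OC)C(=C)/C=C\B1OC(C)(C)C(C)(C)O1
F0 | step 18 | none | none
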